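Retrosynthesis: after the 5,5''- and 4',4'''-hydroxyl groups are unmasked, both pyranone rings C are cut at C4–C4a and C4''–C4a'', then at O1–C2 and O1''–C2''. The C8–C8'' axis is cut last, which leads back to 3,5-dimethoxyphenol and an arylpropiolate.
Forward: rings A and B are bought. The axis is made first by oxidative dimerisation of the ortho-lithiated phenol MOM ether, both phenols are then added to the ynoate, and the two rings C close together in the last skeleton-building step.
Enabling feature: in each ring A of the 2,2'-biphenol core, one position ortho to O1 (C8) carries the axis. C4a, which lies between O1 and the C5 oxygen and para to the C7 methoxy group, is therefore the only carbon that an acyl group hung on O1 through C2=C3 can reach.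
Stereochemistry: there is no stereocentre. The Z enol ether geometry (carboxyl cis to O1) comes from anti addition to the alkyne and corrects itself under acid, and the axis is formed without control.

Key step: step 7

Assumption: the target SMILES gives no sense of axial chirality, so the tetra-ortho-substituted 8,8'' axis is built racemic and the target is delivered as the racemate.

Step 1
Reactants: 1 3,5-dimethoxyphenol
Product: 2 1,3-dimethoxy-5-(methoxymethoxy)benzene
Conditions: MOMCl, K2CO3, DMF, 0 °C to rt
Reagents that add atoms: chloromethyl methyl ether, COCCl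
Why: Williamson-type O-alkylation of the phenoxide by the reactive α-chloro ether installs the chelating acetal that will direct the metalation, and no other nucleophilic site competes.

Step 2
Reactants: 2 1,3-dimethoxy-5-(methoxymethoxy)benzene (two molecules)
Product: 4 2,2'-bis(methoxymethoxy)-4,4',6,6'-tetramethoxybiphenyl, via aryllithium 3 (not isolated)
Conditions: n-BuLi, THF, 0 °C to rt; then anhydrous CuCl2, −78 °C to rt
Reagents that add atoms: none
Why: Directed ortho-metalation places lithium at one of the two equivalent CH positions flanked by OMOM and OMe, because the chelating acetal outranks the site between two plain methoxy groups, and copper-mediated oxidative homocoupling (divalent copper reduced to monovalent copper) then joins two aryl groups as known for 2,6-dialkoxyphenyllithiums, giving the axis in racemic form.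

Step 3
Reactants: 4 2,2'-bis(methoxymethoxy)-4,4',6,6'-tetramethoxybiphenyl
Product: 5 4,4',6,6'-tetramethoxybiphenyl-2,2'-diol
Conditions: HCl (cat.), MeOH, 50 °C
Reagents that add atoms: none
Why: Acid-catalysed acetal cleavage (transacetalisation to methanol) removes both MOM groups, since the aryl methyl ethers are inert to dilute HCl and the large excess of methanol intercepts the methoxymethyl cation before it can alkylate the electron-rich rings.

Step 4
Reactants: 6 1-(benzyloxy)-4-iodobenzene; 7 ethyl propiolate
Product: 8 ethyl 3-[4-(benzyloxy)phenyl]prop-2-ynoate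
Conditions: PdCl2(PPh3)2 (2 mol %), CuI (4 mol %), K2CO3, THF, 65 °C, excess 7
Reagents that add atoms: none
Why: Sonogashira coupling (oxidative addition of the aryl iodide to zerovalent palladium, transfer of the copper acetylide, reductive elimination) forms the aryl–alkyne bond, and a carbonate base in place of an amine spares the propiolate from conjugate addition.

Step 5
Reactants: 5 4,4',6,6'-tetramethoxybiphenyl-2,2'-diol; 8 ethyl 3-[4-(benzyloxy)phenyl]prop-2-ynoate (two molecules incorporated)
Product: 9 diethyl (2Z,2'Z)-3,3'-[(4,4',6,6'-tetramethoxybiphenyl-2,2'-diyl)bis(oxy)]bis{3-[4-(benzyloxy)phenyl]acrylate}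
Conditions: Cs2CO3 (0.5 equiv), 8 (3 equiv), DMF, 80 °C, Ar
Reagents that add atoms: none
Why: Base-catalysed oxa-Michael addition of a phenoxide to an arylpropiolate (first stage of the Ruhemann chromone synthesis) forms each O1–C2 bond, protonation of the allenolate anti to the incoming oxygen gives the Z enol ether, and excess ynoate with heating carries the mono-adduct on to the bis-adduct because any intramolecular ketal formation is reversible by E1cB whereas addition to the alkyne is not.

Step 6
Reactants: 9 diethyl (2Z,2'Z)-3,3'-[(4,4',6,6'-tetramethoxybiphenyl-2,2'-diyl)bis(oxy)]bis{3-[4-(benzyloxy)phenyl]acrylate}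
Product: 11 (2Z,2'Z)-3,3'-[(4,4',6,6'-tetramethoxybiphenyl-2,2'-diyl)bis(oxy)]bis{3-[4-(benzyloxy)phenyl]acrylic acid}, via dilithium dicarboxylate 10 (not isolated)
Conditions: LiOH, THF–EtOH–H2O, 40 °C; then 1 M HCl, 0 °C, pH 3
Reagents that add atoms: lithium hydroxide, [Li+].[OH-]
Why: Ester saponification by acyl substitution succeeds because the β-carbon is shielded by its two aryl-bearing substituents and made electron-rich by the enol ether oxygen, so hydroxide attacks the ester carbonyl, and cold acidification protonates the carboxylate without hydrolysing the enol ethers.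

Step 7
Reactants: 11 (2Z,2'Z)-3,3'-[(4,4',6,6'-tetramethoxybiphenyl-2,2'-diyl)bis(oxy)]bis{3-[4-(benzyloxy)phenyl]acrylic acid}
Product: 13 4',4'''-bis(benzyloxy)-5,5'',7,7''-tetramethoxy-8,8''-biflavone, via bis(trifluoroacetic) mixed anhydride 12 (not isolated)
Conditions: (CF3CO)2O (2.5 equiv), CH2Cl2, 0 °C to rt
Reagents that add atoms: none
Why: Trifluoroacetic anhydride turns each carboxyl group into the mixed anhydride 12, which ionises in the trifluoroacetic acid released to a vinylogous acylium ion; its carbon C4 (C4'') is attacked by C4a (C4a'') of the adjoining ring A and loss of the proton restores aromaticity, so C4–C4a and C4''–C4a'' form in one flask. The closest known reaction type is the intramolecular Friedel–Crafts acylation of 3-aryloxycinnamic acids to flavones (second stage of the Ruhemann chromone synthesis), and anhydride-promoted cycloacylation of aryloxy acids onto di- and trialkoxyarene rings is established. Each of the two rings C closes as a six-membered ring by electrophilic aromatic substitution, 6-exo at the acyl carbon with the C4=O bond left outside the ring. No stereocentre is created, and the C8–C8'' axis, locked by four ortho substituents, is not touched. Site selectivity is required and the substrate secures it: the O1–C2=C3 tether lets C4 reach only the two positions ortho to O1, C8 is occupied by the axis, C6 is out of reach, and C4a is activated by O1 and the 5-methoxy group (ortho) and by the 7-methoxy group (para). Chemoselectivity rests on the same activation, since an E arm could close only onto a ring B position meta to the benzyloxy group while acid equilibrates E to Z through the C2 oxocarbenium ion, near-stoichiometric anhydride at 0 °C keeps trifluoroacetylation of C6 slow until the new carbonyl group has deactivated ring A, and benzyl ethers tolerate trifluoroacetic acid at room temperature.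

Step 8
Reactants: 13 4',4'''-bis(benzyloxy)-5,5'',7,7''-tetramethoxy-8,8''-biflavone
Product: 15 4',4''',5,5''-tetrahydroxy-7,7''-dimethoxy-8,8''-biflavone (7,7''-di-O-methylcupressuflavone, CNP0151059.0), via tetrakis(dichloroboryl) ether 14 (not isolated)
Conditions: BCl3 (excess), C6HMe5, CH2Cl2, −78 °C to 0 °C; then H2O–THF, rt
Reagents that add atoms: none
Why: Lewis acid ether cleavage is selective because BCl3 is held in a six-membered chelate between the C4 carbonyl and the peri 5-methoxy oxygen, so chloride demethylates only there, the benzyl ethers ionise at low temperature with pentamethylbenzene trapping the benzyl cation, and the unchelated 7-methoxy groups are inert to BCl3 at or below 0 °C.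

Compound list
1 | 3,5-dimethoxyphenol | COc1cc(O)cc(OC)c1 | starting material
2 | 1,3-dimethoxy-5-(methoxymethoxy)benzene | COCOc1cc(OC)cc(OC)c1 | intermediate
3 | [2,4-dimethoxy-6-(methoxymethoxy)phenyl]lithium (not isolated) | [Li]c1c(OC)cc(OC)cc1OCOC | intermediate
4 | 2,2'-bis(methoxymethoxy)-4,4',6,6'-tetramethoxybiphenyl | COCOc1cc(OC)cc(OC)c1-c1c(OC)cc(OC)cc1OCOC | intermediate
5 | 4,4',6,6'-tetramethoxybiphenyl-2,2'-diol | COc1cc(O)c(-c2c(O)cc(OC)cc2OC)c(OC)c1 | intermediate
6 | 1-(benzyloxy)-4-iodobenzene | Ic1ccc(OCc2ccccc2)cc1 | starting material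
7 | ethyl propiolate | C#CC(=O)OCC | starting material
8 | ethyl 3-[4-(benzyloxy)phenyl]prop-2-ynoate | CCOC(=O)C#Cc1ccc(OCc2ccccc2)cc1 | intermediate
9 | diethyl (2Z,2'Z)-3,3'-[(4,4',6,6'-tetramethoxybiphenyl-2,2'-diyl)bis(oxy)]bis{3-[4-(benzyloxy)phenyl]acrylate} | COc1cc(OC)c(-c2c(OC)cc(OC)cc2O/C(=C\C(=O)OCC)c2ccc(OCc3ccccc3)cc2)c(O/C(=C\C(=O)OCC)c2ccc(OCc3ccccc3)cc2)c1 | intermediate
10 | dilithium salt of diacid 11 (not isolated) | COc1cc(OC)c(-c2c(OC)cc(OC)cc2O/C(=C\C(=O)[O-])c2ccc(OCc3ccccc3)cc2)c(O/C(=C\C(=O)[O-])c2ccc(OCc3ccccc3)cc2)c1.[Li+].[Li+] | intermediate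
11 | (2Z,2'Z)-3,3'-[(4,4',6,6'-tetramethoxybiphenyl-2,2'-diyl)bis(oxy)]bis{3-[4-(benzyloxy)phenyl]acrylic acid} | COc1cc(OC)c(-c2c(OC)cc(OC)cc2O/C(=C\C(=O)O)c2ccc(OCc3ccccc3)cc2)c(O/C(=C\C(=O)O)c2ccc(OCc3ccccc3)cc2)c1 | intermediate
12 | bis(trifluoroacetic) mixed anhydride of diacid 11 (not isolated) | COc1cc(OC)c(-c2c(OC)cc(OC)cc2O/C(=C\C(=O)OC(=O)C(F)(F)F)c2ccc(OCc3ccccc3)cc2)c(O/C(=C\C(=O)OC(=O)C(F)(F)F)c2ccc(OCc3ccccc3)cc2)c1 | intermediate
13 | 4',4'''-bis(benzyloxy)-5,5'',7,7''-tetramethoxy-8,8''-biflavone | COc1cc(OC)c2c(=O)cc(-c3ccc(OCc4ccccc4)cc3)oc2c1-c1c(OC)cc(OC)c2c(=O)cc(-c3ccc(OCc4ccccc4)cc3)oc12 | intermediate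
14 | 4',4''',5,5''-tetrakis(dichloroboryloxy)-7,7''-dimethoxy-8,8''-biflavone (not isolated) | COc1cc(OB(Cl)Cl)c2c(=O)cc(-c3ccc(OB(Cl)Cl)cc3)oc2c1-c1c(OC)cc(OB(Cl)Cl)c2c(=O)cc(-c3ccc(OB(Cl)Cl)cc3)oc12 | intermediate
15 | 4',4''',5,5''-tetrahydroxy-7,7''-dimethoxy-8,8''-biflavone, racemic | COc1cc(O)c2c(=O)cc(-c3ccc(O)cc3)oc2c1-c1c(OC)cc(O)c2c(=O)cc(-c3ccc(O)cc3)oc12 | target

Total step count: 8
Longest linear sequence: 7 (steps 1, 2, 3, 5, 6, 7, 8). Step 4 is the convergent branch.

Steps most likely to fail

Step 5. Conjugate addition to the donor-substituted ynoate may be slow. The mono-adduct may also be captured by its own neighbouring phenoxide in a second, intramolecular addition, so that the second arm is never attached. The fallback forms the C–O bonds before the axis. It sets out from 1, which is iodinated ortho to the hydroxyl group with N-iodosuccinimide in CH2Cl2 at 0 °C to give 2-iodo-3,5-dimethoxyphenol F1, separated from any para isomer. Base-catalysed addition of this monomeric phenol to 8 gives ethyl (Z)-3-[4-(benzyloxy)phenyl]-3-(2-iodo-3,5-dimethoxyphenoxy)acrylate F2, in which no second phenol is at hand. Ullmann reductive homocoupling of F2 with activated copper powder in DMF at about 140 °C then makes the C8–C8'' bond and comes back to the route at 9.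

Step 2. Metalation may occur partly at the CH between the two methoxy groups. The hindered arylcopper species may also be protonated or chlorinated instead of coupling. The fallback separates metalation from bond formation and replaces the oxidative coupling by a reductive one. It sets out from 2, which is lithiated as before and quenched with I2 to give 2-iodo-1,5-dimethoxy-3-(methoxymethoxy)benzene F3, a compound that can be freed from a regioisomer before the axis is made. Ullmann coupling of F3 with copper powder in hot DMF comes back to the route at 4.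

Step 7. The donor-stabilised acylium ion may be too weak an electrophile, only one arm may close, C6 may be trifluoroacetylated, or adventitious water may hydrolyse the enol ethers. The fallback makes C4–C4a intermolecularly first and closes ring C at O1–C2. It sets out from 5, whose chelation-controlled ortho-acetylation (Ac2O, BF3·OEt2, Fries type, as known for 3,5-dimethoxyphenol) gives 1,1'-(2,2'-dihydroxy-4,4',6,6'-tetramethoxybiphenyl-3,3'-diyl)diethanone F4. Twofold Claisen–Schmidt condensation with commercial 4-(benzyloxy)benzaldehyde (KOH, EtOH) gives the bis-(E)-chalcone F5. Oxidative cyclisation with catalytic I2 in DMSO at 130 °C comes back to the route at 13.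

Further compounds
F1 | step 5 | 2-iodo-3,5-dimethoxyphenol | COc1cc(O)c(I)c(OC)c1
F2 | step 5 | ethyl (Z)-3-[4-(benzyloxy)phenyl]-3-(2-iodo-3,5-dimethoxyphenoxy)acrylate | COc1cc(OC)c(I)c(O/C(=C\C(=O)OCC)c2ccc(OCc3ccccc3)cc2)c1
F3 | step 2 | 2-iodo-1,5-dimethoxy-3-(methoxymethoxy)benzene | COCOc1cc(OC)cc(OC)c1I
F4 | step 7 | 1,1'-(2,2'-dihydroxy-4,4',6,6'-tetramethoxybiphenyl-3,3'-diyl)diethanone | CC(=O)c1c(OC)cc(OC)c(-c2c(OC)cc(OC)c(C(C)=O)c2O)c1O
F5 | step 7 | (2E,2'E)-1,1'-(2,2'-dihydroxy-4,4',6,6'-tetramethoxybiphenyl-3,3'-diyl)bis{3-[4-(benzyloxy)phenyl]prop-2-en-1-one} | O=C(/C=C/c1ccc(OCc2ccccc2)cc1)c1c(OC)cc(OC)c(-c2c(OC)cc(OC)c(C(=O)/C=C/c3ccc(OCc4ccccc4)cc3)c2O)c1O
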